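**Plan**
- Retrosynthesis: after removal of the two phenol benzyl groups, the two ring C–H bonds at C3 and C4 of the oxolane are cut (one syn addition of H2). This leads back to a 3,4-disubstituted 2,5-dihydrofuran that still carries the carbinol.
- Enabling feature: ring O1 is flanked by two unsubstituted CH2 groups (C2, C5) and both side chains sit on the C3–C4 bond, so the ring is the 1,4-adduct of oxygen to a 2,3-disubstituted buta-1,3-diene. Cutting O1–C5 and rejoining O1 to C3 gives the 1,2-adduct, a 2-substituted 2-vinyloxirane (three-membered ring O1–C2–C3, vinyl group C4=C5).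
- The oxirane goes back to the diene carbinol (directed epoxidation), the two =CH2 groups to an internal alkyne plus ethylene, and the carbinol C–C(sp) bond to O-benzylvanillin plus a 3-arylpropyne.
- Forward: the chain is joined by alkynylation, then diene, then oxirane (three-membered ring), then ring expansion to the five-membered ring, then hydrogenation and deprotection.
- Stereochemistry: the carbinol centre comes from ligand-controlled alkynylation. Both ring centres (cis) come from one hydroxyl-directed syn hydrogenation under A(1,3) control.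

Key step: step 6

Remark: the ProPhenol antipode that gives the 1R carbinol is assumed to be the (S,S)-ligand; if a test run shows the opposite sense, the (R,R)-ligand is used.
Remark: the carbinol centre keeps one spatial arrangement from 7 to 14; its descriptor is R up to 12 and S in 13 and 14 only because the CIP rank of the neighbouring carbon falls on hydrogenation.

Step 1
Reactants: 1 1-(benzyloxy)-4-bromo-2-methoxybenzene; 2 methoxyallene (1-methoxypropa-1,2-diene)
Product: 4 1-(benzyloxy)-2-methoxy-4-(prop-2-yn-1-yl)benzene, via arylmagnesium bromide 3 (not isolated)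
Conditions: Mg, THF, rt to 40 °C; then CuBr (5 mol%), 2, THF, −20 °C to rt; aq. NH4Cl
Reagents that add atoms: none
Why: Copper-catalysed SN2' displacement of methoxide from methoxyallene by the aryl Grignard reagent should give the 3-arylpropyne directly, the benzyl ether being inert to magnesium.

Step 2
Reactants: 4 1-(benzyloxy)-2-methoxy-4-(prop-2-yn-1-yl)benzene; 5 4-(benzyloxy)-3-methoxybenzaldehyde
Product: 7 (1R)-1,4-bis[4-(benzyloxy)-3-methoxyphenyl]but-2-yn-1-ol, via methylzinc acetylide 6 (not isolated)
Conditions: 4 (2 equiv), Me2Zn (2 equiv), (S,S)-ProPhenol (10 mol%), Ph3PO (20 mol%), toluene, 0 °C to rt; then 5, 4 °C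
Reagents that add atoms: none
Why: Dinuclear zinc–ProPhenol catalysed enantioselective alkynylation of an aryl aldehyde, in which the chiral zinc pocket selects the aldehyde face and so sets the carbinol centre (1R).

Step 3
Reactants: 7 (1R)-1,4-bis[4-(benzyloxy)-3-methoxyphenyl]but-2-yn-1-ol
Product: 8 (1R)-1-[4-(benzyloxy)-3-methoxyphenyl]-3-[4-(benzyloxy)-3-methoxybenzyl]-2-methylidenebut-3-en-1-ol
Conditions: second-generation Grubbs catalyst RuCl2(=CHPh)(H2IMes)(PCy3) (5–10 mol%), ethylene (1 atm), toluene, 80 °C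
Reagents that add atoms: ethylene, C=C
Why: Ethylene–alkyne cross (enyne) metathesis should turn the internal alkyne into the 2,3-disubstituted buta-1,3-diene without touching the propargylic stereocentre.

Step 4
Reactants: 8 (1R)-1-[4-(benzyloxy)-3-methoxyphenyl]-3-[4-(benzyloxy)-3-methoxybenzyl]-2-methylidenebut-3-en-1-ol
Product: 9 (R)-[4-(benzyloxy)-3-methoxyphenyl](2-{3-[4-(benzyloxy)-3-methoxyphenyl]prop-1-en-2-yl}oxiran-2-yl)methanol (epimer mixture at the oxirane carbon)
Conditions: VO(acac)2 (3–5 mol%), t-BuOOH (1.3 equiv, decane), CH2Cl2, 0 °C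
Reagents that add atoms: tert-butyl hydroperoxide, CC(C)(C)OO
Why: Hydroxyl-directed epoxidation by the vanadium alkylperoxide reaches only the allylic alkene (the homoallylic one is far slower) and gives the 2-substituted 2-vinyloxirane; the new oxirane centre (erythro expected to prevail) is of no consequence because step 6 erases it.

Step 5
Reactants: 9 (R)-[4-(benzyloxy)-3-methoxyphenyl](2-{3-[4-(benzyloxy)-3-methoxyphenyl]prop-1-en-2-yl}oxiran-2-yl)methanol
Product: 10 tert-butyl{(R)-[4-(benzyloxy)-3-methoxyphenyl](2-{3-[4-(benzyloxy)-3-methoxyphenyl]prop-1-en-2-yl}oxiran-2-yl)methoxy}dimethylsilane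
Conditions: TBSCl, imidazole, DMAP (cat.), DMF, rt to 40 °C
Reagents that add atoms: tert-butyldimethylsilyl chloride, CC(C)(C)[Si](C)(C)Cl
Why: Standard silylation masks the carbinol so that it can neither bind copper nor start a semipinacol hydride shift next to the oxirane during the ring expansion.

Step 6
Reactants: 10 tert-butyl{(R)-[4-(benzyloxy)-3-methoxyphenyl](2-{3-[4-(benzyloxy)-3-methoxyphenyl]prop-1-en-2-yl}oxiran-2-yl)methoxy}dimethylsilane
Product: 11 tert-butyl{(R)-[4-(benzyloxy)-3-methoxyphenyl]{4-[4-(benzyloxy)-3-methoxybenzyl]-2,5-dihydrofuran-3-yl}methoxy}dimethylsilane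
Conditions: Cu(hfacac)2 (5 mol%), toluene, 110–150 °C, sealed tube
Reagents that add atoms: none
Why: Cu(hfacac)2 is reduced in situ to a monovalent copper species that opens the allylic C–O bond of the oxirane by SN2' oxidative addition at the vinyl terminus, giving an oxa-cupracycle of trivalent copper bound to the alkoxide oxygen and to the former =CH2 carbon. C–O reductive elimination then joins the oxirane oxygen to that carbon, so the three-membered ring O–CH2–C grows by the two vinyl carbons into the five-membered ring O–CH2–C=C–CH2, a formal 1,3-shift of oxygen. The closest known reaction type is the copper-catalysed ring expansion of vinyl oxiranes to 2,5-dihydrofurans, with the thermal and iodide-catalysed rearrangements of butadiene monoepoxide as relatives. The only ring closed is the oxolane ring, by O–C bond formation at the allyl terminus (equivalent to 5-exo-tet attack of the alkoxide on the cisoid sigma-allyl copper carbon). No stereocentre is created: the oxirane carbon becomes sp2, which removes the epimer mixture of step 4, and the silylated carbinol centre is not involved. The step needs the 1,3-shift to win over a hydride shift to an aldehyde and over ionisation at the benzylic carbon; the soft copper catalyst attacking the alkene (instead of a hard Lewis acid ionising the C–O bond), the silyl ether in place of a free hydroxyl, and a closure that by itself places both CH2–O groups cis on the new ring alkene should secure this.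

Step 7
Reactants: 11 tert-butyl{(R)-[4-(benzyloxy)-3-methoxyphenyl]{4-[4-(benzyloxy)-3-methoxybenzyl]-2,5-dihydrofuran-3-yl}methoxy}dimethylsilane
Product: 12 (R)-[4-(benzyloxy)-3-methoxyphenyl]{4-[4-(benzyloxy)-3-methoxybenzyl]-2,5-dihydrofuran-3-yl}methanol
Conditions: Bu4NF, THF, 0 °C
Reagents that add atoms: none
Why: Fluoride-induced Si–O cleavage frees the allylic alcohol needed as directing group under non-acidic conditions that should not ionise the benzylic, allylic C–O bond.

Step 8
Reactants: 12 (R)-[4-(benzyloxy)-3-methoxyphenyl]{4-[4-(benzyloxy)-3-methoxybenzyl]-2,5-dihydrofuran-3-yl}methanol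
Product: 13 (S)-[4-(benzyloxy)-3-methoxyphenyl]{(3R,4S)-4-[4-(benzyloxy)-3-methoxybenzyl]oxolan-3-yl}methanol
Conditions: [Ir(cod)(PCy3)(py)]PF6 (5–10 mol%), H2 (1 atm, higher pressure if slow), CH2Cl2, 0 °C to rt
Reagents that add atoms: none
Why: Hydroxyl-directed homogeneous hydrogenation of a tetrasubstituted alkene: A(1,3) strain with the benzylic CH2 on C4 holds the carbinol C–H in the alkene plane, so the iridium bound to the hydroxyl adds both hydrogens to one face, which makes the two ring substituents cis (3R,4S) and fixes them relative to the carbinol centre.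

Step 9
Reactants: 13 (S)-[4-(benzyloxy)-3-methoxyphenyl]{(3R,4S)-4-[4-(benzyloxy)-3-methoxybenzyl]oxolan-3-yl}methanol
Product: 14 4-{[(3S,4R)-4-[(S)-hydroxy(4-hydroxy-3-methoxyphenyl)methyl]oxolan-3-yl]methyl}-2-methoxyphenol
Conditions: H2 (1 atm), Pd/C (10 wt% palladium on carbon), EtOAc–EtOH, rt, stopped at full conversion
Reagents that add atoms: none
Why: Hydrogenolysis of the two aryl benzyl ethers on palladium under neutral conditions should be much faster than cleavage of the secondary benzylic C–OH bond and gives the target.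

**Compound list**
1 | 1-(benzyloxy)-4-bromo-2-methoxybenzene | COc1cc(Br)ccc1OCc1ccccc1 | starting material
2 | methoxyallene (1-methoxypropa-1,2-diene) | COC=C=C | starting material
3 | [4-(benzyloxy)-3-methoxyphenyl]magnesium bromide | COc1cc([Mg]Br)ccc1OCc1ccccc1 | intermediate
4 | 1-(benzyloxy)-2-methoxy-4-(prop-2-yn-1-yl)benzene | COc1cc(CC#C)ccc1OCc1ccccc1 | intermediate
5 | 4-(benzyloxy)-3-methoxybenzaldehyde | COc1cc(C=O)ccc1OCc1ccccc1 | starting material
6 | {3-[4-(benzyloxy)-3-methoxyphenyl]prop-1-yn-1-yl}(methyl)zinc | C[Zn]C#CCc1ccc(OCc2ccccc2)c(OC)c1 | intermediate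
7 | (1R)-1,4-bis[4-(benzyloxy)-3-methoxyphenyl]but-2-yn-1-ol | COc1cc(CC#C[C@H](O)c2ccc(OCc3ccccc3)c(OC)c2)ccc1OCc1ccccc1 | intermediate
8 | (1R)-1-[4-(benzyloxy)-3-methoxyphenyl]-3-[4-(benzyloxy)-3-methoxybenzyl]-2-methylidenebut-3-en-1-ol | COc1cc(CC(=C)C(=C)[C@H](O)c2ccc(OCc3ccccc3)c(OC)c2)ccc1OCc1ccccc1 | intermediate
9 | (R)-[4-(benzyloxy)-3-methoxyphenyl](2-{3-[4-(benzyloxy)-3-methoxyphenyl]prop-1-en-2-yl}oxiran-2-yl)methanol, both epimers at the oxirane carbon | COc1cc(CC(=C)C2(CO2)[C@H](O)c2ccc(OCc3ccccc3)c(OC)c2)ccc1OCc1ccccc1 | intermediate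
10 | tert-butyl{(R)-[4-(benzyloxy)-3-methoxyphenyl](2-{3-[4-(benzyloxy)-3-methoxyphenyl]prop-1-en-2-yl}oxiran-2-yl)methoxy}dimethylsilane, both epimers at the oxirane carbon | COc1cc(CC(=C)C2(CO2)[C@H](O[Si](C)(C)C(C)(C)C)c2ccc(OCc3ccccc3)c(OC)c2)ccc1OCc1ccccc1 | intermediate
11 | tert-butyl{(R)-[4-(benzyloxy)-3-methoxyphenyl]{4-[4-(benzyloxy)-3-methoxybenzyl]-2,5-dihydrofuran-3-yl}methoxy}dimethylsilane | COc1cc(CC2=C(COC2)[C@H](O[Si](C)(C)C(C)(C)C)c2ccc(OCc3ccccc3)c(OC)c2)ccc1OCc1ccccc1 | intermediate
12 | (R)-[4-(benzyloxy)-3-methoxyphenyl]{4-[4-(benzyloxy)-3-methoxybenzyl]-2,5-dihydrofuran-3-yl}methanol | COc1cc(CC2=C(COC2)[C@H](O)c2ccc(OCc3ccccc3)c(OC)c2)ccc1OCc1ccccc1 | intermediate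
13 | (S)-[4-(benzyloxy)-3-methoxyphenyl]{(3R,4S)-4-[4-(benzyloxy)-3-methoxybenzyl]oxolan-3-yl}methanol | COc1cc(C[C@@H]2COC[C@@H]2[C@H](O)c2ccc(OCc3ccccc3)c(OC)c2)ccc1OCc1ccccc1 | intermediate
14 | 4-{[(3S,4R)-4-[(S)-hydroxy(4-hydroxy-3-methoxyphenyl)methyl]oxolan-3-yl]methyl}-2-methoxyphenol | COc1cc(C[C@@H]2COC[C@@H]2[C@H](O)c2ccc(O)c(OC)c2)ccc1O | target

Total step count: 9
Longest linear sequence: 9 steps (1 to 14; aldehyde 5 enters at step 2)

**Steps most likely to fail**

Step 6. The oxirane may open by ionisation with a hydride shift to an aldehyde, or the hindered quaternary centre may slow the copper turnover until the benzylic silyl ether starts to ionise. Fallback, from 10 back to 11, through a halohydrin in two stages. MgI2·OEt2 in Et2O–toluene at −20 °C to rt opens the vinyloxirane, and the allylic iodides equilibrate to the primary iodide with the tetrasubstituted alkene, (2E)-2-{(R)-[4-(benzyloxy)-3-methoxyphenyl][(tert-butyldimethylsilyl)oxy]methyl}-3-[4-(benzyloxy)-3-methoxybenzyl]-4-iodobut-2-en-1-ol F1. Ag2O in Et2O at rt then closes the isomer with CH2OH and CH2 iodide cis by 5-exo-tet etherification to 11, the other isomer being fed back through the iodide equilibrium.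

Step 8. Facial control may be lost, the ring alkene may migrate to the enol ether position, or the benzylic allylic alcohol may ionise on the cationic iridium centre. Fallback, from 11 back to 13, replacing substrate direction by catalyst control with the silyl ether kept in place. Hydrogenation of 11 with a chiral iridium phosphine–oxazoline complex [Ir(cod)(tBu-PHOX)][B(C6H3(CF3)2)4] (ligand antipode matched to the substrate), H2 (50 bar), CH2Cl2, should give tert-butyl{(S)-[4-(benzyloxy)-3-methoxyphenyl]{(3R,4S)-4-[4-(benzyloxy)-3-methoxybenzyl]oxolan-3-yl}methoxy}dimethylsilane F2. Bu4NF in THF then gives 13.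

Step 9. Over-reduction by hydrogenolysis of the benzylic C–OH bond, which becomes easier once the para phenol is free. Fallback, from 13 back to 14, masking the carbinol during hydrogenolysis. TESCl and imidazole in DMF give triethyl{(S)-[4-(benzyloxy)-3-methoxyphenyl]{(3R,4S)-4-[4-(benzyloxy)-3-methoxybenzyl]oxolan-3-yl}methoxy}silane F3. H2 over Pd/C in EtOAc gives 4-{[(3S,4R)-4-{(S)-(4-hydroxy-3-methoxyphenyl)[(triethylsilyl)oxy]methyl}oxolan-3-yl]methyl}-2-methoxyphenol F4. HF·pyridine buffered with pyridine in THF at 0 °C (non-basic, so that no quinone methide forms) then gives 14.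

**Further compounds**
F1 | step 6 | (2E)-2-{(R)-[4-(benzyloxy)-3-methoxyphenyl][(tert-butyldimethylsilyl)oxy]methyl}-3-[4-(benzyloxy)-3-methoxybenzyl]-4-iodobut-2-en-1-ol | OC/C(=C(\CI)Cc1ccc(OCc2ccccc2)c(OC)c1)[C@H](O[Si](C)(C)C(C)(C)C)c1ccc(OCc2ccccc2)c(OC)c1
F2 | step 8 | tert-butyl{(S)-[4-(benzyloxy)-3-methoxyphenyl]{(3R,4S)-4-[4-(benzyloxy)-3-methoxybenzyl]oxolan-3-yl}methoxy}dimethylsilane | COc1cc(C[C@@H]2COC[C@@H]2[C@H](O[Si](C)(C)C(C)(C)C)c2ccc(OCc3ccccc3)c(OC)c2)ccc1OCc1ccccc1
F3 | step 9 | triethyl{(S)-[4-(benzyloxy)-3-methoxyphenyl]{(3R,4S)-4-[4-(benzyloxy)-3-methoxybenzyl]oxolan-3-yl}methoxy}silane | COc1cc(C[C@@H]2COC[C@@H]2[C@H](O[Si](CC)(CC)CC)c2ccc(OCc3ccccc3)c(OC)c2)ccc1OCc1ccccc1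
F4 | step 9 | 4-{[(3S,4R)-4-{(S)-(4-hydroxy-3-methoxyphenyl)[(triethylsilyl)oxy]methyl}oxolan-3-yl]methyl}-2-methoxyphenol | COc1cc(C[C@@H]2COC[C@@H]2[C@H](O[Si](CC)(CC)CC)c2ccc(O)c(OC)c2)ccc1O
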